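**Retrosynthetic overview**
- The route rests on the C2=C3 bond of ring C, which carries ring B on C2 and an oxygen on C3. An alkyne placed between the C4 carbonyl and ring B can therefore take the C8a hydroxyl at C2 (O1–C2 bond) and an iodine at C3 in one anti addition.
- Working back from the target: the four O-benzyl groups (hydrogenolysis), the 3-O-methyl group, C3–O (from C3–I through a boronate), then O1–C2 and C3–I together (iodocyclisation of an ortho-hydroxyaryl ynone).
- The ynone is cut at C3–C4: a ring B arylacetylide adds to an O-silylated ring A salicylaldehyde, followed by oxidation and desilylation. The alkyne carbon that becomes C3 comes from the Ohira–Bestmann reagent.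
- Ring A aldehyde comes from 2,4,6-trihydroxybenzaldehyde: Baeyer–Villiger oxidation exchanges its formyl carbon for the C8 methoxy oxygen, and hydroxyl-directed formylation puts the C4 carbon back next to the C8a hydroxyl. Ring B alkyne comes from isovanillin.
- Rings A and B are aromatic from the start; ring C is the only ring formed and closes last, in the key step.

Key step: step 16

Remark: the target has no stereocentre; propargylic alcohol 20 is carried as the racemate and its carbinol centre is erased by the oxidation in step 14.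

**Ring A aldehyde (steps 1–7)**

Step 1
Reactants: 1 2,4,6-trihydroxybenzaldehyde
Product: 2 2,4-bis(benzyloxy)-6-hydroxybenzaldehyde
Conditions: BnBr (2.05 equiv), K2CO3 (2.1 equiv), DMF, 0 °C to rt
Reagents that add atoms: benzyl bromide BrCc1ccccc1
Why: Williamson etherification in which the 4-OH and one ortho OH are alkylated, while the last ortho OH is held in a hydrogen bond to the formyl group and resists alkylation, so two equivalents of benzyl bromide should stop at the bis-ether.

Step 2
Reactants: 2 2,4-bis(benzyloxy)-6-hydroxybenzaldehyde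
Product: 3 2,4-bis(benzyloxy)-6-(methoxymethoxy)benzaldehyde
Conditions: MOMCl, iPr2NEt, CH2Cl2, 0 °C to rt
Reagents that add atoms: chloromethyl methyl ether COCCl
Why: O-alkylation of the chelated phenol by the very reactive alpha-chloro ether (acetal formation) gives a MOM group, which cannot migrate to a neighbouring oxygen and so keeps the future C8a oxygen marked through the next steps.

Step 3
Reactants: 3 2,4-bis(benzyloxy)-6-(methoxymethoxy)benzaldehyde
Product: 5 2,4-bis(benzyloxy)-6-(methoxymethoxy)phenol, via aryl formate 4 (not isolated)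
Conditions: mCPBA, CH2Cl2, 0 °C to rt; aq. NaHCO3 wash; then K2CO3 (cat.), MeOH, rt
Reagents that add atoms: meta-chloroperoxybenzoic acid OOC(=O)c1cccc(Cl)c1
Why: Baeyer–Villiger (Dakin-type) oxidation in which the electron-rich trioxygenated aryl group migrates, and mild methanolysis of the aryl formate frees the phenol oxygen that will become the C8 methoxy oxygen; acetal and benzyl ethers are inert.

Step 4
Reactants: 5 2,4-bis(benzyloxy)-6-(methoxymethoxy)phenol
Product: 6 1,5-bis(benzyloxy)-2-methoxy-3-(methoxymethoxy)benzene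
Conditions: MeI, K2CO3, DMF, rt
Reagents that add atoms: iodomethane CI
Why: Williamson methylation of the only free phenol fixes the methoxy group between the benzyloxy and the MOM-oxy substituents without any regiochemical choice.

Step 5
Reactants: 6 1,5-bis(benzyloxy)-2-methoxy-3-(methoxymethoxy)benzene
Product: 7 3,5-bis(benzyloxy)-2-methoxyphenol
Conditions: HCl (conc., cat.), MeOH/THF, 45 °C
Reagents that add atoms: none
Why: Acid-catalysed acetal exchange with methanol removes the MOM group as dimethoxymethane, while benzyl and methyl aryl ethers are stable to dilute HCl.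

Step 6
Reactants: 7 3,5-bis(benzyloxy)-2-methoxyphenol
Product: 8 4,6-bis(benzyloxy)-2-hydroxy-3-methoxybenzaldehyde
Conditions: MgCl2, Et3N, (CH2O)n, MeCN, reflux; then 1 M HCl
Reagents that add atoms: paraformaldehyde (formaldehyde) C=O
Why: Casnati–Skattebøl ortho-formylation, in which the magnesium phenoxide delivers formaldehyde to the ortho carbon and a second formaldehyde takes up hydride; the only free ortho position is C6, so the carbon between the two benzyloxy groups is not touched.

Step 7
Reactants: 8 4,6-bis(benzyloxy)-2-hydroxy-3-methoxybenzaldehyde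
Product: 9 4,6-bis(benzyloxy)-2-[(tert-butyldimethylsilyl)oxy]-3-methoxybenzaldehyde
Conditions: TBSCl, imidazole, DMF, rt
Reagents that add atoms: tert-butyldimethylsilyl chloride CC(C)(C)[Si](C)(C)Cl
Why: Imidazole-promoted O-silylation masks the acidic phenol before the acetylide addition and can later be removed by fluoride without touching benzyl ethers.

**Ring B alkyne (steps 8–12)**

Step 8
Reactants: 10 isovanillin (3-hydroxy-4-methoxybenzaldehyde)
Product: 11 3-(benzyloxy)-4-methoxybenzaldehyde
Conditions: BnBr, K2CO3, DMF, rt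
Reagents that add atoms: benzyl bromide BrCc1ccccc1
Why: Williamson etherification of the single phenol.

Step 9
Reactants: 11 3-(benzyloxy)-4-methoxybenzaldehyde
Product: 13 3-(benzyloxy)-4-methoxyphenol, via aryl formate 12 (not isolated)
Conditions: mCPBA, CH2Cl2, rt; aq. NaHCO3 wash; then K2CO3 (cat.), MeOH, rt
Reagents that add atoms: meta-chloroperoxybenzoic acid OOC(=O)c1cccc(Cl)c1
Why: Baeyer–Villiger oxidation with migration of the para-methoxy-activated aryl group, then formate methanolysis, turns the formyl carbon into the oxygen that becomes the 4'-oxygen of ring B.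

Step 10
Reactants: 13 3-(benzyloxy)-4-methoxyphenol
Product: 14 2,4-bis(benzyloxy)-1-methoxybenzene
Conditions: BnBr, K2CO3, DMF, rt
Reagents that add atoms: benzyl bromide BrCc1ccccc1
Why: Williamson etherification of the only free phenol.

Step 11
Reactants: 14 2,4-bis(benzyloxy)-1-methoxybenzene
Product: 16 2,4-bis(benzyloxy)-5-methoxybenzaldehyde, via iminium chloride 15 (not isolated)
Conditions: POCl3, DMF, 0 °C to 70 °C; then ice-water
Reagents that add atoms: N,N-dimethylformamide CN(C)C=O; water O
Why: Vilsmeier–Haack formylation at C5, which is para to one benzyloxy group and ortho to the other and is not flanked on both sides, as in the formylation of 1,2,4-trimethoxybenzene to the 2,4,5-trialkoxybenzaldehyde.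

Step 12
Reactants: 16 2,4-bis(benzyloxy)-5-methoxybenzaldehyde; 17 dimethyl (1-diazo-2-oxopropyl)phosphonate
Product: 18 1,5-bis(benzyloxy)-2-ethynyl-4-methoxybenzene
Conditions: K2CO3, MeOH/THF, rt
Reagents that add atoms: dimethyl (1-diazo-2-oxopropyl)phosphonate COP(=O)(OC)C(=[N+]=[N-])C(C)=O
Why: Ohira–Bestmann variant of the Seyferth–Gilbert homologation, in which methanolysis of the acetyl group gives the diazomethylphosphonate anion, and olefination, loss of N2 and 1,2-hydrogen shift give the terminal alkyne under conditions that spare aryl ethers.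

**Coupling and ynone (steps 13–15)**

Step 13
Reactants: 18 1,5-bis(benzyloxy)-2-ethynyl-4-methoxybenzene; 9 4,6-bis(benzyloxy)-2-[(tert-butyldimethylsilyl)oxy]-3-methoxybenzaldehyde
Product: 20 rac-1-{4,6-bis(benzyloxy)-2-[(tert-butyldimethylsilyl)oxy]-3-methoxyphenyl}-3-[2,4-bis(benzyloxy)-5-methoxyphenyl]prop-2-yn-1-ol, via lithium acetylide 19 (not isolated)
Conditions: 18 (1.2 equiv), n-BuLi (1.15 equiv), THF, −78 °C; then 9, −78 °C; aq. NH4Cl at −78 °C
Reagents that add atoms: none
Why: 1,2-Addition of a lithium acetylide to an aldehyde forms the C3–C4 bond; the alkyne C–H is the only acidic site, the cold quench should forestall oxygen-to-oxygen silyl migration, and the carbinol centre forms as a racemate that is removed in step 14.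

Step 14
Reactants: 20 rac-propargylic alcohol
Product: 21 1-{4,6-bis(benzyloxy)-2-[(tert-butyldimethylsilyl)oxy]-3-methoxyphenyl}-3-[2,4-bis(benzyloxy)-5-methoxyphenyl]prop-2-yn-1-one
Conditions: MnO2 (activated, excess), CH2Cl2, rt
Reagents that add atoms: none
Why: Activated MnO2 oxidises the benzylic–propargylic alcohol chemoselectively and leaves ethers, silyl ether and alkyne untouched.

Step 15
Reactants: 21 O-silyl ynone
Product: 22 1-[4,6-bis(benzyloxy)-2-hydroxy-3-methoxyphenyl]-3-[2,4-bis(benzyloxy)-5-methoxyphenyl]prop-2-yn-1-one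
Conditions: Bu4NF, AcOH, THF, 0 °C
Reagents that add atoms: none
Why: Fluoride-induced cleavage of the aryl silyl ether, with acetic acid protonating the phenoxide at once so that base-mediated closure to an aurone or a halogen-free flavone should not start; the phenol is then held by a hydrogen bond to the ketone.

**Key step and end game (steps 16–19)**

Step 16
Reactants: 22 ortho-hydroxyaryl ynone
Product: 23 5,7-bis(benzyloxy)-2-[2,4-bis(benzyloxy)-5-methoxyphenyl]-3-iodo-8-methoxy-4H-chromen-4-one (5,7,2',4'-tetrakis(benzyloxy)-3-iodo-8,5'-dimethoxyflavone)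
Conditions: ICl (1.05 equiv, 1 M in CH2Cl2), CH2Cl2, −78 °C, dark; then aq. Na2S2O3
Reagents that add atoms: iodine monochloride ClI
Why: ICl delivers iodine to the alkyne carbon next to the carbonyl (C3), because the positive charge that develops at C2 is stabilised by the 2',4'-dioxygenated ring B and C2 is also the beta carbon of the ynone; the C8a hydroxyl then adds to C2 anti to iodine and loss of HCl gives the 3-iodo-4-pyranone. The closest known reaction type is the ICl-induced iodocyclisation of ortho-oxygenated aryl alkynones to 3-iodochromones. Ring C closes in the 6-endo-dig mode, forming the O1–C2 and C3–I bonds, and no stereocentre is created. The step needs the C8a oxygen to win over the 2'-benzyloxy oxygen (5-endo closure onto C3 to a benzofuran), over the 5-benzyloxy oxygen (closure onto C2 to the isomeric chromone) and over 5-exo attack at C3 (aurone). The free phenol is the only non-alkylated and therefore most nucleophilic oxygen, the alkyne polarisation sends the nucleophile to C2, and a benzyl ether could close only after losing its benzyl group. One equivalent of ICl at −78 °C should keep iodination of the electron-rich arenes behind the faster attack on the push-pull alkyne.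

Step 17
Reactants: 23 3-iodoflavone
Product: 25 5,7,2',4'-tetrakis(benzyloxy)-3-hydroxy-8,5'-dimethoxyflavone, via pinacol boronate 24 (not isolated)
Conditions: PdCl2(dppf) (5 mol %), B2pin2, KOAc, 1,4-dioxane, 80 °C; then 30% H2O2, aq. NaHCO3, THF, 0 °C
Reagents that add atoms: hydrogen peroxide OO; bis(pinacolato)diboron CC1(C)OB(OC1(C)C)B1OC(C)(C)C(C)(C)O1 (its boron stays only in intermediate 24)
Why: Miyaura borylation of the C3–I bond (oxidative addition, acetate-assisted transmetalation, reductive elimination) followed by peroxide-induced 1,2-shift of C3 from boron to oxygen gives the enol form, that is the 3-hydroxyflavone, and the weakly basic peroxide should spare the pyranone ring.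

Step 18
Reactants: 25 3-hydroxyflavone
Product: 26 5,7,2',4'-tetrakis(benzyloxy)-3,8,5'-trimethoxyflavone
Conditions: MeI, K2CO3, DMF, rt
Reagents that add atoms: iodomethane CI
Why: Williamson O-methylation of the acidic 3-hydroxyl, which is the only free OH in the molecule.

Step 19
Reactants: 26 tetrabenzyl trimethoxyflavone
Product: 27 5,7,2',4'-tetrahydroxy-3,8,5'-trimethoxyflavone
Conditions: H2 (1 atm), Pd/C (10 wt %), THF/MeOH, rt
Reagents that add atoms: none
Why: Hydrogenolysis of the four benzyl aryl ethers over Pd/C, while the methyl ethers and the tetrasubstituted, vinylogous-ester C2=C3 bond of the flavone should not be reduced at 1 atm and rt.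

**Compound list**
1 | 2,4,6-trihydroxybenzaldehyde | O=Cc1c(O)cc(O)cc1O | starting material
2 | 2,4-bis(benzyloxy)-6-hydroxybenzaldehyde | O=Cc1c(O)cc(OCc2ccccc2)cc1OCc1ccccc1 | intermediate
3 | 2,4-bis(benzyloxy)-6-(methoxymethoxy)benzaldehyde | COCOc1cc(OCc2ccccc2)cc(OCc2ccccc2)c1C=O | intermediate
4 | 2,4-bis(benzyloxy)-6-(methoxymethoxy)phenyl formate (not isolated) | COCOc1cc(OCc2ccccc2)cc(OCc2ccccc2)c1OC=O | intermediate
5 | 2,4-bis(benzyloxy)-6-(methoxymethoxy)phenol | COCOc1cc(OCc2ccccc2)cc(OCc2ccccc2)c1O | intermediate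
6 | 1,5-bis(benzyloxy)-2-methoxy-3-(methoxymethoxy)benzene | COCOc1cc(OCc2ccccc2)cc(OCc2ccccc2)c1OC | intermediate
7 | 3,5-bis(benzyloxy)-2-methoxyphenol | COc1c(O)cc(OCc2ccccc2)cc1OCc1ccccc1 | intermediate
8 | 4,6-bis(benzyloxy)-2-hydroxy-3-methoxybenzaldehyde | COc1c(O)c(C=O)c(OCc2ccccc2)cc1OCc1ccccc1 | intermediate
9 | 4,6-bis(benzyloxy)-2-[(tert-butyldimethylsilyl)oxy]-3-methoxybenzaldehyde | COc1c(O[Si](C)(C)C(C)(C)C)c(C=O)c(OCc2ccccc2)cc1OCc1ccccc1 | intermediate
10 | isovanillin (3-hydroxy-4-methoxybenzaldehyde) | COc1ccc(C=O)cc1O | starting material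
11 | 3-(benzyloxy)-4-methoxybenzaldehyde | COc1ccc(C=O)cc1OCc1ccccc1 | intermediate
12 | 3-(benzyloxy)-4-methoxyphenyl formate (not isolated) | COc1ccc(OC=O)cc1OCc1ccccc1 | intermediate
13 | 3-(benzyloxy)-4-methoxyphenol | COc1ccc(O)cc1OCc1ccccc1 | intermediate
14 | 2,4-bis(benzyloxy)-1-methoxybenzene | COc1ccc(OCc2ccccc2)cc1OCc1ccccc1 | intermediate
15 | N-{[2,4-bis(benzyloxy)-5-methoxyphenyl]methylidene}-N-methylmethanaminium chloride (not isolated) | COc1cc(C=[N+](C)C)c(OCc2ccccc2)cc1OCc1ccccc1.[Cl-] | intermediate
16 | 2,4-bis(benzyloxy)-5-methoxybenzaldehyde | COc1cc(C=O)c(OCc2ccccc2)cc1OCc1ccccc1 | intermediate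
17 | dimethyl (1-diazo-2-oxopropyl)phosphonate | COP(=O)(OC)C(=[N+]=[N-])C(C)=O | starting material
18 | 1,5-bis(benzyloxy)-2-ethynyl-4-methoxybenzene | COc1cc(C#C)c(OCc2ccccc2)cc1OCc1ccccc1 | intermediate
19 | lithium [2,4-bis(benzyloxy)-5-methoxyphenyl]ethynide (not isolated) | [Li]C#Cc1cc(OC)c(OCc2ccccc2)cc1OCc1ccccc1 | intermediate
20 | rac-1-{4,6-bis(benzyloxy)-2-[(tert-butyldimethylsilyl)oxy]-3-methoxyphenyl}-3-[2,4-bis(benzyloxy)-5-methoxyphenyl]prop-2-yn-1-ol | COc1cc(C#CC(O)c2c(O[Si](C)(C)C(C)(C)C)c(OC)c(OCc3ccccc3)cc2OCc2ccccc2)c(OCc2ccccc2)cc1OCc1ccccc1 | intermediate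
21 | 1-{4,6-bis(benzyloxy)-2-[(tert-butyldimethylsilyl)oxy]-3-methoxyphenyl}-3-[2,4-bis(benzyloxy)-5-methoxyphenyl]prop-2-yn-1-one | COc1cc(C#CC(=O)c2c(O[Si](C)(C)C(C)(C)C)c(OC)c(OCc3ccccc3)cc2OCc2ccccc2)c(OCc2ccccc2)cc1OCc1ccccc1 | intermediate
22 | 1-[4,6-bis(benzyloxy)-2-hydroxy-3-methoxyphenyl]-3-[2,4-bis(benzyloxy)-5-methoxyphenyl]prop-2-yn-1-one | COc1cc(C#CC(=O)c2c(O)c(OC)c(OCc3ccccc3)cc2OCc2ccccc2)c(OCc2ccccc2)cc1OCc1ccccc1 | intermediate
23 | 5,7-bis(benzyloxy)-2-[2,4-bis(benzyloxy)-5-methoxyphenyl]-3-iodo-8-methoxy-4H-chromen-4-one | COc1cc(-c2oc3c(OC)c(OCc4ccccc4)cc(OCc4ccccc4)c3c(=O)c2I)c(OCc2ccccc2)cc1OCc1ccccc1 | intermediate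
24 | 5,7-bis(benzyloxy)-2-[2,4-bis(benzyloxy)-5-methoxyphenyl]-8-methoxy-3-(4,4,5,5-tetramethyl-1,3,2-dioxaborolan-2-yl)-4H-chromen-4-one (not isolated) | COc1cc(-c2oc3c(OC)c(OCc4ccccc4)cc(OCc4ccccc4)c3c(=O)c2B2OC(C)(C)C(C)(C)O2)c(OCc2ccccc2)cc1OCc1ccccc1 | intermediate
25 | 5,7-bis(benzyloxy)-2-[2,4-bis(benzyloxy)-5-methoxyphenyl]-3-hydroxy-8-methoxy-4H-chromen-4-one | COc1cc(-c2oc3c(OC)c(OCc4ccccc4)cc(OCc4ccccc4)c3c(=O)c2O)c(OCc2ccccc2)cc1OCc1ccccc1 | intermediate
26 | 5,7-bis(benzyloxy)-2-[2,4-bis(benzyloxy)-5-methoxyphenyl]-3,8-dimethoxy-4H-chromen-4-one | COc1cc(-c2oc3c(OC)c(OCc4ccccc4)cc(OCc4ccccc4)c3c(=O)c2OC)c(OCc2ccccc2)cc1OCc1ccccc1 | intermediate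
27 | 5,7,2',4'-tetrahydroxy-3,8,5'-trimethoxyflavone | COc1cc(-c2oc3c(OC)c(O)cc(O)c3c(=O)c2OC)c(O)cc1O | target

**Step count**
Total: 19 steps. Longest linear sequence: 14 steps (steps 1–7, then 13–19); the ring B branch (steps 8–12) joins at step 13.

**Steps most likely to fail**

1. Step 16 (key iodocyclisation). Electrophilic iodination of the electron-rich arenes (C6 of ring A, C3' of ring B) may compete with alkyne activation. ICl may also add across the triple bond without ring closure, or closure may take the 5-membered course. Fallback, setting out from 22 and returning at 23: conjugate addition of diethylamine to the ynone (Et2NH, EtOH, rt) should give the enaminone (E)-1-[4,6-bis(benzyloxy)-2-hydroxy-3-methoxyphenyl]-3-[2,4-bis(benzyloxy)-5-methoxyphenyl]-3-(diethylamino)prop-2-en-1-one F1, which fixes the nucleophile-accepting carbon as C2. Treatment of F1 with I2 (CHCl3, rt) then iodinates the enaminone alpha carbon, and the phenol displaces diethylamine at C2 by addition–elimination, as in the known iodine-mediated closure of ortho-hydroxyaryl enaminones to 3-iodochromones. This gives 23 with a much milder electrophile than ICl; either enaminone geometry converges on 23.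

2. Step 17 (C3–I to C3–OH). Reductive loss of iodine, slow transmetalation at the crowded C3 position flanked by the carbonyl and the ortho-substituted ring B, or protodeboronation in the hot acetate medium may erode the boronate before oxidation. Fallback, setting out from 23 and returning at 24: iodine–magnesium exchange with iPrMgCl·LiCl (THF, −40 °C) should give chloro{5,7-bis(benzyloxy)-2-[2,4-bis(benzyloxy)-5-methoxyphenyl]-8-methoxy-4-oxo-4H-chromen-3-yl}magnesium F2. F2 is trapped cold with 2-isopropoxy-4,4,5,5-tetramethyl-1,3,2-dioxaborolane to give boronate 24 without palladium or heating, and 24 is oxidised at once as in step 17 to 25.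

3. Step 13 (acetylide addition). Addition to the doubly ortho-substituted, electron-rich aldehyde may be slow, and on warming the silyl group may migrate from the phenolic oxygen to the new alkoxide, which would expose the phenol and open a path to quinone-methide decomposition. Fallback, setting out from 9 and returning at 21: Pinnick oxidation (NaClO2, NaH2PO4, 2-methyl-2-butene, t-BuOH/H2O) should give 4,6-bis(benzyloxy)-2-[(tert-butyldimethylsilyl)oxy]-3-methoxybenzoic acid F3. Neutral activation with 1-chloro-N,N,2-trimethylprop-1-en-1-amine (CH2Cl2, rt) gives 4,6-bis(benzyloxy)-2-[(tert-butyldimethylsilyl)oxy]-3-methoxybenzoyl chloride F4. Acyl Sonogashira coupling of F4 with alkyne 18 (PdCl2(PPh3)2, CuI, Et3N, THF, rt) then gives ynone 21 directly, so that no alkoxide is ever formed next to the silyl ether and step 14 is not needed.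

**Further compounds**
F1 | step 16 | (E)-1-[4,6-bis(benzyloxy)-2-hydroxy-3-methoxyphenyl]-3-[2,4-bis(benzyloxy)-5-methoxyphenyl]-3-(diethylamino)prop-2-en-1-one | CCN(CC)/C(=C/C(=O)c1c(O)c(OC)c(OCc2ccccc2)cc1OCc1ccccc1)c1cc(OC)c(OCc2ccccc2)cc1OCc1ccccc1
F2 | step 17 | chloro{5,7-bis(benzyloxy)-2-[2,4-bis(benzyloxy)-5-methoxyphenyl]-8-methoxy-4-oxo-4H-chromen-3-yl}magnesium | COc1cc(-c2oc3c(OC)c(OCc4ccccc4)cc(OCc4ccccc4)c3c(=O)c2[Mg]Cl)c(OCc2ccccc2)cc1OCc1ccccc1
F3 | step 13 | 4,6-bis(benzyloxy)-2-[(tert-butyldimethylsilyl)oxy]-3-methoxybenzoic acid | COc1c(O[Si](C)(C)C(C)(C)C)c(C(=O)O)c(OCc2ccccc2)cc1OCc1ccccc1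
F4 | step 13 | 4,6-bis(benzyloxy)-2-[(tert-butyldimethylsilyl)oxy]-3-methoxybenzoyl chloride | COc1c(O[Si](C)(C)C(C)(C)C)c(C(=O)Cl)c(OCc2ccccc2)cc1OCc1ccccc1
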